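At the reading, 15 d after mixing, I wanted to know how the Z charged was shared among its forms, so the scheme and the charges come first.

    Z.J ⇌ G (K1 = 1.0, k1 = 0.31 h⁻¹)
    Z + J → Z.J, rate k2*[Z]^0.5*[J] (k2 = 0.28 L⁰·⁵ mol⁻⁰·⁵ h⁻¹)

Z 41 mM; J 82.0 mM; time 15 d

- the reaction counts as stopped when no species that holds the Z changes by six tenths of a point or more over the second half of the time
- run time (flask): 15 d

- which holds at 15 d: what has brought the reaction to rest, or that it has not come to rest (J has run out first / it is still moving / all of Z has reacted / forward and back rates have come level)
- part of the Z gone at 15 d
- the Z.J standing at 15 d, as a percentage of the Z charged
- the G standing at 15 d, as a percentage of the Z charged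

First I asked which charge ends the making of Z.J in the flask. There the reach stood at 2.00, the reach being the J charged as a fraction of the Z charged. It lay above one, so Z was the limiting reagent, and the share of Z that J could turn was 100%.

That raised the question of time. J in the flask could not fall below 50.0% of its own charge, and at that floor the square root of the Z fraction falls steadily, reaching zero by 35.3 h. This is shorter than the time, which holds 10.2 such spans, so I expected Z to have fully reacted.

Last I asked how the turned share divides in the flask. Z.J and G relax together with a half-life of 1.12 h, far shorter than the time, and 290 such half-lives lay between my bound for the Z and the reading. So I took the balance, with Z.J at 50.0% and G at 50.0%.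

The forecast said all of Z has reacted, with 100% of the Z gone, Z.J at 50% and G at 50%, on the ground that “Z reaches exactly zero in finite time”, at 28 h, inside my bound.

The simulated flask gave all of Z has reacted, with 100% of the Z gone, Z.J at 50.0% and G at 50.0%.

With the turning of Z.J into G taken away, Z.J in the flask, at its reach of 2.00, stood at 100% against 50.0%, and that turning is why Z.J there held 50.0%. The neighbour flask, charged with 100 mM of Z, had a reach of 0.820, below one, and it ended with 0% of its J and 18% of its Z left. Its reach, split by the same balance, gave 41.0%, and Z.J in that neighbour stood at 41.0%.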